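**Plan**
Numbering of each half: C1(=C12)–C2(=O)–C3–C4–C5–C6–C7–C8(C13H3)–C9–C10–C11(CH3)2, with C9 also bonded to C1 and C4, and C11 to C5. Ring A = C1, C2, C3, C4, C9; ring B = C4 to C9; ring C = C4, C5, C11, C10, C9; primes mark the saturated half.
Cuts, in retrosynthetic order: C3–C12' (Michael dimerisation of the α-methylene ketone monomer), C8–C9 (radical closure of ring B), C4–C9, C1–C2 and C2–C3 (Pauson–Khand reaction), C9–C10 (acetylide alkylation), C5–C11 (allylic alkylation).
Enabling feature: rings A and C are a cis-fused diquinane that can exist as the C1=C9 enone, which makes C9 an acceptor carbon 1,3 to C5 across ring C. C8 and C13 are a terminal alkene plus one hydrogen atom, so a butenyl chain on C5 closes ring B on C9.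
Forward order: chain assembly (C5–C11, then C9–C10), rings A and C together, ring B, unmasking of C1=C12, union of two monomers.
C12 travels from the alkyne as CH2OTBS on C1. This avoids a C1 versus C3 choice in a late methylenation and biases the C8 centre through A(1,3) strain.
Stereochemistry: C5 comes from the chiral iridium catalyst; C4, then C9 and C8, then C3 and C1' follow from C5 by substrate control.

Key step: step 9

Assumption: the (Ra,R,R) phosphoramidite is taken to give the 3S branched ester (otherwise its mirror image is used), and the C1-substituted ketones after the key step are drawn as the epimer expected from protonation anti to the C8 methyl group; the other epimer converges in the elimination.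

**Step 1**
Reactants: 1 pent-4-enal; 2 ethyl (triphenylphosphoranylidene)acetate
Product: 3 ethyl (2E)-hepta-2,6-dienoate
Conditions: CH2Cl2, 0 °C to rt
Reagents that add atoms: none
Why: Wittig olefination with a stabilised ylide is E-selective and needs no external base, so the enolisable aldehyde and the terminal alkene are untouched.

**Step 2**
Reactants: 3 ethyl (2E)-hepta-2,6-dienoate
Product: 4 (2E)-hepta-2,6-dien-1-ol
Conditions: DIBAL-H (2.2 equiv), CH2Cl2, −78 °C; aqueous Rochelle salt
Reagents that add atoms: none
Why: DIBAL-H reduces the conjugated ester in the 1,2 sense to the allylic alcohol without touching either alkene.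

**Step 3**
Reactants: 4 (2E)-hepta-2,6-dien-1-ol
Product: 5 (2E)-hepta-2,6-dien-1-yl methyl carbonate
Conditions: ClCO2Me, pyridine, CH2Cl2, 0 °C
Reagents that add atoms: methyl chloroformate, COC(=O)Cl
Why: Acylation of the primary alcohol with a chloroformate gives the carbonate leaving group, whose ionisation later releases the methoxide that activates the silyl nucleophile.

**Step 4**
Reactants: 5 (2E)-hepta-2,6-dien-1-yl methyl carbonate; 6 1-methoxy-2-methyl-1-(trimethylsilyloxy)prop-1-ene
Product: 7 methyl (3S)-3-ethenyl-2,2-dimethylhept-6-enoate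
Conditions: [Ir(cod)Cl]2 (2 mol %), (Ra,R,R)-BINOL-derived N,N-bis(1-phenylethyl)phosphoramidite (4 mol %, pre-activated with n-PrNH2), 6 (1.5 equiv), THF, 25–40 °C
Reagents that add atoms: none
Why: In this iridium-catalysed asymmetric allylic alkylation with a silyl ketene acetal, decarboxylative ionisation gives the allyl complex and methoxide, methoxide desilylates 6, and the ester enolate attacks the substituted terminus so that the ligand sets C5 as 3S; the linear E carbonate is chosen over the racemic branched isomer because the allyl complexes from the latter interconvert too slowly for full enantioconvergence.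

**Step 5**
Reactants: 7 methyl (3S)-3-ethenyl-2,2-dimethylhept-6-enoate
Product: 8 (3S)-3-ethenyl-2,2-dimethylhept-6-en-1-ol
Conditions: LiAlH4, Et2O, 0 °C to rt
Reagents that add atoms: none
Why: Hydride reduction of the hindered α-quaternary ester to the neopentyl alcohol leaves the isolated alkenes and the non-enolisable C5 centre unchanged.

**Step 6**
Reactants: 8 (3S)-3-ethenyl-2,2-dimethylhept-6-en-1-ol
Product: 9 (3S)-3-ethenyl-2,2-dimethylhept-6-en-1-yl trifluoromethanesulfonate
Conditions: Tf2O, pyridine, CH2Cl2, −78 to 0 °C; short silica plug, used at once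
Reagents that add atoms: trifluoromethanesulfonic anhydride, O=S(=O)(OS(=O)(=O)C(F)(F)F)C(F)(F)F
Why: Sulfonylation at oxygen gives a neopentyl triflate, which has no β-hydrogen to lose, is stable enough for rapid isolation and is far more reactive than a tosylate or halide.

**Step 7**
Reactants: 9 (3S)-3-ethenyl-2,2-dimethylhept-6-en-1-yl trifluoromethanesulfonate; 10 tert-butyldimethyl(prop-2-yn-1-yloxy)silane
Product: 12 tert-butyl{[(6S)-6-ethenyl-5,5-dimethyldec-9-en-2-yn-1-yl]oxy}dimethylsilane, via lithium acetylide 11 (not isolated)
Conditions: 10, n-BuLi, THF, −78 °C; DMPU; then 9, −78 °C to rt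
Reagents that add atoms: n-butyllithium, [Li]CCCC (lithium of 11 only)
Why: SN2 alkylation of a lithium acetylide by a primary triflate in THF/DMPU is the known way to force substitution at a neopentyl carbon, elimination being impossible, and it brings in C9, C1 and the protected C12 at once.

**Step 8**
Reactants: 12 tert-butyl{[(6S)-6-ethenyl-5,5-dimethyldec-9-en-2-yn-1-yl]oxy}dimethylsilane
Product: 13 (6S,6aS)-6-(but-3-en-1-yl)-3-{[(tert-butyldimethylsilyl)oxy]methyl}-5,5-dimethyl-4,5,6,6a-tetrahydropentalen-2(1H)-one
Conditions: Co2(CO)8 (10 mol %), tetramethylthiourea (60 mol %), CO (1 atm), toluene, 70 °C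
Reagents that add atoms: carbon monoxide, [C-]#[O+]
Why: The intramolecular Pauson–Khand [2+2+1] reaction of the 1,6-enyne closes rings A and C at once, leaves alone the butenyl alkene (which would have to form a seven-membered ring), places the alkyne substituent on C1 next to the carbonyl, and sets C4 because the C5 chain takes the exo position in the cobaltacycle, cis to C4–H and trans to C3.

**Step 9**
Reactants: 13 (6S,6aS)-6-(but-3-en-1-yl)-3-{[(tert-butyldimethylsilyl)oxy]methyl}-5,5-dimethyl-4,5,6,6a-tetrahydropentalen-2(1H)-one
Product: 14 (1S,2R,5S,6S,9S)-2-{[(tert-butyldimethylsilyl)oxy]methyl}-9,11,11-trimethyltricyclo[4.3.2.0(1,5)]undecan-3-one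
Conditions: Fe(acac)3 (30 mol %), PhSiH3 (3 equiv), EtOH (0.02 M), 60 °C
Reagents that add atoms: none
Why: An iron hydride formed from Fe(acac)3 and PhSiH3 delivers a hydrogen atom to the terminal CH2 of the butenyl chain, which becomes the methyl carbon C13 and leaves a nucleophilic secondary radical at C8; this radical adds to the enone β-carbon C9, and the tertiary α-keto radical at C1 is reduced by divalent iron to the enolate and protonated by ethanol, so the closest known reaction type is the iron-catalysed reductive alkene–enone coupling (hydrogen-atom-transfer Giese reaction) in its intramolecular, quaternary-centre-forming form. Ring B closes in the 6-exo-trig mode, which bridges ring C and gives the bicyclo[3.2.1]octane. C9 is fixed by the tether, since the chain sits on the face of ring C that carries C4–H and can reach only that face of C9, which keeps rings A and C cis-fused. C8 is set in a chair-like transition state with the methyl group on the C4 side (pseudoaxial on ring B), because the pseudoequatorial alternative lies over the C1–C12 bond, which is held in the enone plane on the C10 side, and suffers A(1,3) strain with the CH2OTBS group; this is the reason for carrying C12 through the step. C1 is protonated from the face away from the C8 methyl group, and its configuration is of no consequence because step 11 removes it. The step needs hydrogen-atom transfer to the electron-neutral terminal alkene ahead of the tetrasubstituted electron-poor enone, which the polarity and steric preference of the iron hydride provide, and it needs cyclisation ahead of radical reduction, which the activated acceptor, the lack of a good hydrogen donor and the chain buttressed by the gem-dimethyl group support.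

**Step 10**
Reactants: 14 (1S,2R,5S,6S,9S)-2-{[(tert-butyldimethylsilyl)oxy]methyl}-9,11,11-trimethyltricyclo[4.3.2.0(1,5)]undecan-3-one
Product: 15 (1S,2R,5S,6S,9S)-2-(hydroxymethyl)-9,11,11-trimethyltricyclo[4.3.2.0(1,5)]undecan-3-one
Conditions: HF·pyridine, THF, 0 °C to rt
Reagents that add atoms: none
Why: Cleavage of the primary TBS ether with an acidic fluoride source frees the β-hydroxy ketone without the retro-aldol loss of formaldehyde that a basic fluoride source could cause.

**Step 11**
Reactants: 15 (1S,2R,5S,6S,9S)-2-(hydroxymethyl)-9,11,11-trimethyltricyclo[4.3.2.0(1,5)]undecan-3-one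
Product: 17 (1S,5S,6S,9S)-9,11,11-trimethyl-2-methylidenetricyclo[4.3.2.0(1,5)]undecan-3-one (suberosenone), via primary mesylate 16 (not isolated)
Conditions: MsCl, Et3N, CH2Cl2, 0 °C; then DBU, 0 °C to rt; used at once
Reagents that add atoms: methanesulfonyl chloride, CS(=O)(=O)Cl (mesyl group of 16 only)
Why: Mesylation and E1cB elimination of a β-hydroxy ketone is the standard entry to an α-methylene ketone, can only give the C1=C12 alkene because C9 is quaternary, and erases the C1 centre.

**Step 12**
Reactants: 17 (1S,5S,6S,9S)-9,11,11-trimethyl-2-methylidenetricyclo[4.3.2.0(1,5)]undecan-3-one (two molecules, one as donor and one as acceptor)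
Product: 20 target, via lithium dienolate 18 (not isolated), via dimer lithium enolate 19 (not isolated)
Conditions: 17 (1 equiv) added to LiHMDS (1.05 equiv), THF, −78 °C; then 17 (1 equiv), −78 to −40 °C; AcOH, −78 °C
Reagents that add atoms: lithium hexamethyldisilazide, [Li]N([Si](C)(C)C)[Si](C)(C)C (lithium of 18 and 19 only)
Why: The kinetic cross-conjugated lithium dienolate (C3 is the only enolisable position of 17) undergoes Michael addition to the exocyclic methylene C12' of a second molecule, reacting at C3 on the convex face of the A/C diquinane (cis to C4–H, trans to C5), and the hindered C1' enolate is then protonated cold from the face opposite the C8' methyl group, which places C12' cis to C8' as in the target.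

**Compound list**
1 | pent-4-enal | C=CCCC=O | starting material
2 | ethyl (triphenylphosphoranylidene)acetate | CCOC(=O)C=P(c1ccccc1)(c1ccccc1)c1ccccc1 | starting material
3 | ethyl (2E)-hepta-2,6-dienoate | C=CCC/C=C/C(=O)OCC | intermediate
4 | (2E)-hepta-2,6-dien-1-ol | C=CCC/C=C/CO | intermediate
5 | (2E)-hepta-2,6-dien-1-yl methyl carbonate | C=CCC/C=C/COC(=O)OC | intermediate
6 | 1-methoxy-2-methyl-1-(trimethylsilyloxy)prop-1-ene | COC(O[Si](C)(C)C)=C(C)C | starting material
7 | methyl (3S)-3-ethenyl-2,2-dimethylhept-6-enoate | COC(=O)C(C)(C)[C@@H](CCC=C)C=C | intermediate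
8 | (3S)-3-ethenyl-2,2-dimethylhept-6-en-1-ol | OCC(C)(C)[C@@H](CCC=C)C=C | intermediate
9 | (3S)-3-ethenyl-2,2-dimethylhept-6-en-1-yl trifluoromethanesulfonate | O=S(=O)(OCC(C)(C)[C@@H](CCC=C)C=C)C(F)(F)F | intermediate
10 | tert-butyldimethyl(prop-2-yn-1-yloxy)silane | C#CCO[Si](C)(C)C(C)(C)C | starting material
11 | lithium acetylide of 10 | [Li]C#CCO[Si](C)(C)C(C)(C)C | intermediate
12 | tert-butyl{[(6S)-6-ethenyl-5,5-dimethyldec-9-en-2-yn-1-yl]oxy}dimethylsilane | CC(C)(C)[Si](C)(C)OCC#CCC(C)(C)[C@@H](CCC=C)C=C | intermediate
13 | (6S,6aS)-6-(but-3-en-1-yl)-3-{[(tert-butyldimethylsilyl)oxy]methyl}-5,5-dimethyl-4,5,6,6a-tetrahydropentalen-2(1H)-one (C1=C9 enone, chain on C5 cis to C4–H) | O=C1C(CO[Si](C)(C)C(C)(C)C)=C2CC(C)(C)[C@@H](CCC=C)[C@@H]2C1 | intermediate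
14 | (1S,2R,5S,6S,9S)-2-{[(tert-butyldimethylsilyl)oxy]methyl}-9,11,11-trimethyltricyclo[4.3.2.0(1,5)]undecan-3-one | CC(C)(C)[Si](C)(C)OC[C@@H]1C(=O)C[C@H]2[C@@H]3CC[C@H](C)[C@]12CC3(C)C | intermediate
15 | (1S,2R,5S,6S,9S)-2-(hydroxymethyl)-9,11,11-trimethyltricyclo[4.3.2.0(1,5)]undecan-3-one | OC[C@@H]1C(=O)C[C@H]2[C@@H]3CC[C@H](C)[C@]12CC3(C)C | intermediate
16 | [(1S,2R,5S,6S,9S)-9,11,11-trimethyl-3-oxotricyclo[4.3.2.0(1,5)]undecan-2-yl]methyl methanesulfonate | CS(=O)(=O)OC[C@@H]1C(=O)C[C@H]2[C@@H]3CC[C@H](C)[C@]12CC3(C)C | intermediate
17 | (1S,5S,6S,9S)-9,11,11-trimethyl-2-methylidenetricyclo[4.3.2.0(1,5)]undecan-3-one (suberosenone) | C=C1C(=O)C[C@H]2[C@@H]3CC[C@H](C)[C@]12CC3(C)C | intermediate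
18 | lithium C2=C3 dienolate of 17 | C=C1C(O[Li])=C[C@H]2[C@@H]3CC[C@H](C)[C@]12CC3(C)C | intermediate
19 | lithium C1'=C2' enolate of the dimer | C=C1C(=O)[C@H](CC2=C(O[Li])C[C@H]3[C@@H]4CC[C@H](C)[C@]23CC4(C)C)[C@H]2[C@@H]3CC[C@H](C)[C@]12CC3(C)C | intermediate
20 | target (C3 of the enone half joined through C12'H2 to C1' of the saturated half; C3–C12' cis to C4–H, C1'–C12' cis to C8') | C=C1C(=O)[C@H](C[C@@H]2C(=O)C[C@H]3[C@@H]4CC[C@H](C)[C@]23CC4(C)C)[C@H]2[C@@H]3CC[C@H](C)[C@]12CC3(C)C | target

**Step count**
Total: 12 steps. Longest linear sequence: 12 steps, from 1.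

**Steps most likely to fail**

Step 9. Three things could go wrong:
- The secondary C8 radical may be reduced before it cyclises.
- The radical may take the allylic C4–H in a 1,5-hydrogen shift.
- Facial selectivity at C8 may be too low despite the A(1,3) bias.

The fallback sets out from 13 and returns at 14. It ties C13 to C1 for the duration of the bond formation. Irradiation of 13 (about 350 nm, MeCN, rt) should give, by intramolecular enone–alkene [2+2] photocycloaddition, the cyclobutane photoadduct F1, with new bonds C8–C9 and C1–C13. The four-membered ring can only be cis-fused to ring B, so C13 is held next to C1 on the C4 side, which is the required C8 configuration. Samarium diiodide (SmI2, THF/MeOH, 0 °C) should then cleave the C1–C13 bond, which lies α to the ketone and overlaps with the ketyl. This turns C13 into the methyl group and gives 14 after protonation of the enolate.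

Step 12. Three things could go wrong:
- Oligomers may form through the enone that survives in the dimer.
- Proton transfer within the adduct enolate may scramble the sequence.
- Facial control may be lost when C1' is protonated.

The fallback sets out from 14 and 17 and returns at 20. It gives the two halves different roles. Kinetic deprotonation of 14 (LDA, THF, −78 °C) occurs at the less hindered C3 and gives the C3 lithium enolate F2, a donor with no acceptor function. Addition of F2 to 17 and a cold acetic acid quench should give the silyl-protected Michael adduct F3. HF·pyridine frees the hydroxymethyl dimer F4. MsCl/Et3N followed by DBU at 0 °C, by way of the dimer mesylate F5, installs C1=C12 last and gives 20.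

Step 7. Substitution at the neopentyl carbon may be so slow that decomposition or rearrangement of the triflate overtakes it. The fallback sets out from 8 and returns at 12. It builds the alkyne from carbonyl groups instead of displacing a leaving group.
- Dess–Martin oxidation of 8 gives the aldehyde F6.
- Wittig reaction with methoxymethylenetriphenylphosphorane gives the enol ether F7 (E/Z mixture).
- Aqueous acid gives the homologated aldehyde F8.
- Dimethyl (1-diazo-2-oxopropyl)phosphonate with K2CO3 in MeOH gives the terminal alkyne F9.
- n-BuLi and paraformaldehyde give the propargylic alcohol F10.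
- TBSCl and imidazole give 12.

**Further compounds**
F1 | step 9 | cyclobutane photoadduct of 13 (new bonds C8–C9 and C1–C13, C12H2OTBS on C1) | O=C1C[C@H]2[C@@H]3CC[C@@H]4C[C@@]1(CO[Si](C)(C)C(C)(C)C)[C@]24CC3(C)C
F2 | step 12 | C3 lithium enolate of 14 | CC(C)(C)[Si](C)(C)OC[C@@H]1C(O[Li])=C[C@H]2[C@@H]3CC[C@H](C)[C@]12CC3(C)C
F3 | step 12 | silyl-protected Michael adduct (the target with H and CH2OTBS on C1 in place of C1=C12) | CC(C)(C)[Si](C)(C)OC[C@@H]1C(=O)[C@H](C[C@@H]2C(=O)C[C@H]3[C@@H]4CC[C@H](C)[C@]23CC4(C)C)[C@H]2[C@@H]3CC[C@H](C)[C@]12CC3(C)C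
F4 | step 12 | hydroxymethyl dimer | OC[C@@H]1C(=O)[C@H](C[C@@H]2C(=O)C[C@H]3[C@@H]4CC[C@H](C)[C@]23CC4(C)C)[C@H]2[C@@H]3CC[C@H](C)[C@]12CC3(C)C
F5 | step 12 | dimer mesylate | CS(=O)(=O)OC[C@@H]1C(=O)[C@H](C[C@@H]2C(=O)C[C@H]3[C@@H]4CC[C@H](C)[C@]23CC4(C)C)[C@H]2[C@@H]3CC[C@H](C)[C@]12CC3(C)C
F6 | step 7 | (3S)-3-ethenyl-2,2-dimethylhept-6-enal | O=CC(C)(C)[C@@H](CCC=C)C=C
F7 | step 7 | (4S)-4-ethenyl-1-methoxy-3,3-dimethylocta-1,7-diene (E/Z mixture) | COC=CC(C)(C)[C@@H](CCC=C)C=C
F8 | step 7 | (4S)-4-ethenyl-3,3-dimethyloct-7-enal | O=CCC(C)(C)[C@@H](CCC=C)C=C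
F9 | step 7 | (5S)-5-ethenyl-6,6-dimethylnon-1-en-8-yne | C#CCC(C)(C)[C@@H](CCC=C)C=C
F10 | step 7 | (6S)-6-ethenyl-5,5-dimethyldec-9-en-2-yn-1-ol | OCC#CCC(C)(C)[C@@H](CCC=C)C=C
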